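# Total synthesis proposal for alterbrassicicene C (19)

## Analysis of the target

Alterbrassicicene C (19, C21H28O5) is a 5-8-5 fusicoccane. Atom numbers follow the SMILES string: C1 carries the methoxymethyl carbon C15, C3 and C5 are ketones, C4 is the methyl-bearing quaternary carbon, C7 carries the isopropyl group, C10 the hydroxyl, C11 a methyl group, and C8 and C12 are the ether carbons. Ring A is the cyclopentene C1/C2/C12/C13/C14, ring B the cyclooctane C2/C3/C4/C8/C9/C10/C11/C12, and ring C the cyclopentenone C4–C8.

An ether oxygen spans C8 and C12 and turns ring B into a 9-oxabicyclo[3.3.1]nonane. This consists of an oxan-4-ol ring (O, C8, C9, C10, C11, C12) and an oxan-4-one ring (O, C8, C4, C3, C2, C12). Seen from the oxane, rings A and C are spiro-attached at C12 and C8, and C3 is a one-carbon carbonyl bridge between their α carbons C2 and C4.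

There are five stereocentres, (4R,8R,10S,11S,12R). C4, C8 and C12 are locked to each other by ring fusion and bridge: on ring C the C8 oxygen is cis to C3, and C9 is cis to the C4 methyl group. The C10 hydroxyl is axial (endo, pointing at the C3 carbonyl), and the C11 methyl group is equatorial.

The feature the plan rests on is the oxygenation pattern of ring B. The oxygenated carbons C3, C8, C10 and C12 alternate with C4, C9, C11 and C2. Both ether carbons are therefore β to a carbonyl-type carbon: C8 is β to C10, and C12 is β to C3 (and to C1, if C1 is a ketone). The bridge is the footprint of two conjugate additions.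

Sensitive groups are:
- the non-enolisable 1,3-diketone C3/C4/C5, which is open to retro-Claisen cleavage by nucleophilic base;
- two enones;
- the endo C10 hydroxyl, which sits within reach of C3.

The difficulty lies in the contiguous fully substituted pair C4–C8, the bridged medium ring, and the need to derive four stereocentres from a single absolute one.

## Retrosynthetic reasoning

**C10–O (19 from 18).** The carbinol is cut back to the ketone 18. The endo face of C10 is covered by the C3 bridge, so hydride can only arrive from the exo face and must give the axial alcohol. A ketone at C10 also makes C11 epimerisable and makes C8 and C12 β-oxy carbonyl positions, which the key step needs.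

**C1–C15 (18 from 16 and 17; 16 from 15).** The methoxymethyl carbon is removed by a cross-coupling disconnection, which turns C1 into the carbonyl carbon of a 1,3-diketone (15, shown as its C1 enol). This places a second activating group on C2 and makes ring A a derivative of a symmetrical 1,3-dione.

**C8–O and C11–C12 (15 from 13, through 14): the key disconnection.** Both bonds are cut in the retro-conjugate-addition sense. Breaking C11–C12 returns an ethyl ketone and an alkoxy-alkylidene-1,3-dione (14). Breaking C8–O returns an alkylidene at C8 and a tricarbonyl enol (13). These cuts dissolve ring B and both oxygen heterocycles at once and remove three of the four stereocentres present in 15. What is left is 13: rings A and C joined only through the C3 carbonyl, with C4 as the sole stereocentre. The cut is made here because: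
- in 13 the only nucleophile that can reach C8 through a six-membered ring is the ring A oxygen;
- the two ring A carbonyl groups are equivalent;
- ring C forces the new C–O bond onto the face that carries C3.

The forward reaction has to add oxygen to C8, then C11 to C12, and stop at the diketonate.

**C2–C3 (13 from 10 and 11).** The tricarbonyl unit is opened at the acyl–dione bond. This is the standard C-acylation of a cyclic 1,3-dione by a carboxylic acid and joins two fragments of 14 and 5 carbons.

**C8=C9 (10 from 9; 9 from 5 and 7; 5 from 4; 7 from 6).** The alkylidene is cut at the double bond in the vinylogous aldol sense. C8 is the γ carbon of the ring C enone, and because C4 is quaternary it is the only ring position that can be enolised. The electrophile is the aldehyde carbon of 7.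

**C6=C7 and C4–C8 (4 from 3; 3 from 1 and 2).** Ring C is opened at its enone double bond by a 1,4-diketone aldol condensation. The quaternary centre is cut at C4–C8, an alkylation of a β-keto ester by an α-bromo ketone. This alkylation is the only step in which absolute configuration has to be introduced.

## Alternatives that were turned down

Alternative 1: the textbook route. Disconnection: the ether bridge first (C12–O, retro-oxa-Michael), then ring B between preformed ring A and ring C fragments, for example at C2–C3 by a Nozaki–Hiyama–Kishi coupling and oxidation. Forward key step: closure of the eight-membered ring to the hydroxy dienetrione A1, followed by transannular oxa-Michael addition of the C8 hydroxyl to C12 to give 18. Reasons against: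
- The medium ring closes against an entropic penalty and buys no stereochemistry.
- The trans relationship of C3 and C9 on ring C has to be built separately before the closure.
- A1 carries a free tertiary alkoxide precursor at C8 that is β to the C3/C5 diketone carbon C4, so retro-aldol opening of ring C competes with every basic step.
- Two elaborate cyclopentane fragments are needed, so the route is clearly longer.

Alternative 2: de Mayo ring expansion. Disconnection: C2–C3 and C11–C12, with C3–C11 as the bond to be broken. Forward key step: intramolecular [2+2] photocycloaddition of the enolised 2-methylcyclohexane-1,3-dione in vinylogous ester A2 with its tethered ring A enol ether, then retro-aldol cleavage of the cyclobutanol to give 15. Reasons against: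
- The two alkenes are separated by three atoms, so initial five-membered ring closure would join C3 to C12 and C11 to C2, giving the wrong, 1,4-bridged skeleton.
- A2 holds two competing enone chromophores.
- A2 needs a trans-fused bicyclic trione and an enol ether of a tertiary alcohol, so it is harder to reach than 13.

Alternative 3: carbonyl bridge last. Disconnection: C2–C3 and C3–C4, with C3 coming from carbon monoxide. Forward key step: palladium-catalysed carbonylative coupling of the ring A vinyl iodide with the C4 enolate of the ring C ketone in the dispiro oxane A3, giving 19 directly. Reasons against: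
- A3 requires a 2,2,6,6-tetrasubstituted oxane from two ketone-derived carbons, with C2 and C4 both axial; no element in an open oxane controls that relationship, nor the C10/C11 centres.
- Acylation of a tetrasubstituted enolate by an acylpalladium species competes with O-acylation.
- The free C10 hydroxyl would have to be protected.

Key step: step 8

Assumption: in step 1 one antipode of the ammonium catalyst is taken to deliver the (R) centre of 3 with useful selectivity; a calibration run settles the choice.

Remark: the C8=C9 geometry of 9, 10, 12 and 13 is not controlled and is of no consequence, because C8 becomes sp3 in step 8.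

## Route

Step 1
Reactants: 1 tert-butyl 2-methyl-3-oxobutanoate; 2 1-bromo-3-methylbutan-2-one
Product: 3 tert-butyl (2R)-2-acetyl-2,5-dimethyl-4-oxohexanoate
Conditions: 3,4,5-trifluorophenyl-substituted homochiral bis(binaphthyl) N-spiro ammonium bromide (2 mol %, the enantiomer that gives (R)-3), K2CO3 (solid), toluene, −20 °C
Reagents that add atoms: none
Why: Asymmetric phase-transfer alkylation of an α-substituted β-keto ester; the chiral ammonium enolate of 1 is alkylated at carbon by the highly SN2-active α-bromo ketone 2, and the catalyst shields one enolate face so that quaternary C4 should form as the (R) isomer. The tert-butyl ester and the mild solid base limit ester exchange and base-induced loss of 2.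

Step 2
Reactants: 3 tert-butyl (2R)-2-acetyl-2,5-dimethyl-4-oxohexanoate
Product: 4 tert-butyl (1R)-1-methyl-2-oxo-4-(propan-2-yl)cyclopent-3-ene-1-carboxylate
Conditions: KOtBu (20 mol %), tBuOH–THF, 23 → 50 °C
Reagents that add atoms: none
Why: Intramolecular aldol condensation of a 1,4-diketone; the acetyl methyl carbon (C6) adds to the isopropyl ketone (C7) in a 5-exo closure and dehydration gives the conjugated cyclopentenone, the only cyclisation mode that can end in an enone. C4 is quaternary and cannot epimerise, and the hindered alkoxide does not attack the carbonyl groups.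

Step 3
Reactants: 4 tert-butyl (1R)-1-methyl-2-oxo-4-(propan-2-yl)cyclopent-3-ene-1-carboxylate
Product: 5 tert-butyl (1R)-2-[(tert-butyldimethylsilyl)oxy]-1-methyl-4-(propan-2-yl)cyclopenta-2,4-diene-1-carboxylate
Conditions: LDA, THF, −78 °C; then TBSOTf, −78 → 0 °C
Reagents that add atoms: tert-butyldimethylsilyl trifluoromethanesulfonate, CC(C)(C)[Si](C)(C)OS(=O)(=O)C(F)(F)F
Why: With no α' hydrogen (C4 is quaternary) the amide base removes a γ hydrogen, kinetically from the ring methylene C8 and not from the hindered isopropyl methine. O-Silylation of the extended enolate gives the silyloxy diene needed for a vinylogous Mukaiyama aldol reaction.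

Step 4
Reactants: 6 1-hydroxybutan-2-one
Product: 7 2-oxobutanal
Conditions: triacetoxyperiodinane (DMP), CH2Cl2, 0 → 23 °C; filtered solution used at once
Reagents that add atoms: none
Why: Periodinane oxidation of a primary α-hydroxy ketone to the α-keto aldehyde without C–C cleavage. 7 hydrates and oligomerises readily and is therefore carried on as a fresh solution.

Step 5
Reactants: 5 tert-butyl (1R)-2-[(tert-butyldimethylsilyl)oxy]-1-methyl-4-(propan-2-yl)cyclopenta-2,4-diene-1-carboxylate; 7 2-oxobutanal
Product: 9 tert-butyl (1R)-1-methyl-2-oxo-5-(2-oxobutylidene)-4-(propan-2-yl)cyclopent-3-ene-1-carboxylate, via aldol adduct 8 (not isolated)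
Conditions: BF3·OEt2, CH2Cl2, −78 °C; aq. NaHCO3; then MsCl, Et3N, CH2Cl2, 0 → 23 °C
Reagents that add atoms: none
Why: Vinylogous Mukaiyama aldol addition; the silyl dienol ether reacts at its terminal carbon C8 with the aldehyde carbon of 7, which is far more electrophilic than its ketone. Mesylation of the α-hydroxy ketone 8 and E1cB elimination across C8–C9 (C8–H is the vinylogous α hydrogen of the enone) should give the cross-conjugated alkylidene.

Step 6
Reactants: 9 tert-butyl (1R)-1-methyl-2-oxo-5-(2-oxobutylidene)-4-(propan-2-yl)cyclopent-3-ene-1-carboxylate
Product: 10 (1R)-1-methyl-2-oxo-5-(2-oxobutylidene)-4-(propan-2-yl)cyclopent-3-ene-1-carboxylic acid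
Conditions: CF3CO2H, CH2Cl2, 0 °C; concentrated cold, used directly
Reagents that add atoms: none
Why: Acidolysis of the tert-butyl ester by E1 loss of the tert-butyl cation leaves the dienone untouched. The α,α-disubstituted β-keto acid can decarboxylate on warming and is therefore kept cold and used at once.

Step 7
Reactants: 10 (1R)-1-methyl-2-oxo-5-(2-oxobutylidene)-4-(propan-2-yl)cyclopent-3-ene-1-carboxylic acid; 11 cyclopentane-1,3-dione
Product: 13 3-hydroxy-2-{[(1R)-1-methyl-2-oxo-5-(2-oxobutylidene)-4-(propan-2-yl)cyclopent-3-en-1-yl]carbonyl}cyclopent-2-en-1-one, via enol ester 12 (not isolated)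
Conditions: DCC, DMAP (1.2 equiv), CH2Cl2, 0 → 23 °C
Reagents that add atoms: none
Why: Carbodiimide activation gives the O-acyl enol ester 12, and DMAP (acylpyridinium–dionate ion pair) moves the acyl group from oxygen to C2, the established route to 2-acylcycloalkane-1,3-diones. The strongly acidic, chelated tricarbonyl enol 13 is the thermodynamic product and C4 is not touched.

Step 8
Reactants: 13 3-hydroxy-2-{[(1R)-1-methyl-2-oxo-5-(2-oxobutylidene)-4-(propan-2-yl)cyclopent-3-en-1-yl]carbonyl}cyclopent-2-en-1-one
Product: 15 (4R,8R,11R,12R)-tetracyclic enol diketone (oxygen bridge C8–O–C12; C1–OH with C1=C2; ketones at C3, C5 and C10; C6=C7 enone), via dihydropyranone 14 (not isolated)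
Conditions: DBU (2 equiv), LiCl (3 equiv), MeCN, 0 → 40 °C; AcOH quench
Reagents that add atoms: none
Why: Base converts 13 into its tricarbonyl enolate, whose ring A oxygen adds to C8 of the cross-conjugated dienone (6-exo-trig oxa-Michael) to give 14; the ethyl ketone of 14 then enolises toward C11, and this carbon adds to C12 of the alkoxy-alkylidene-1,3-dione (6-exo-trig Michael), which closes the oxan-4-one ring, completes the eight-membered ring B and ends in a stabilised 1,3-diketonate that makes the sequence downhill. The closest known reaction types are the intramolecular oxa-Michael addition of enolised tricarbonyl compounds to enones and the conjugate addition of ketone enolates to 3-acyl-2,3-dihydropyran-4-ones with retention of the ring oxygen. C8 is set by C4: the oxygen is delivered through the C4–C3 tether and can only reach the face of ring C that carries C3, so C9 ends up cis to the C4 methyl group. C12 is set by C8: C11 sits on the pseudo-axial C9 arm and can only reach the same face of the dihydropyranone, which gives the bridged ring system. C11 is set by the Z enolate in a chair-like closure, which places its methyl group equatorial, and the centre stays epimerisable toward that isomer. In the first event oxygen and not carbon must attack, which is secured because C2 would have to close a four-membered ring; the two ring A carbonyl groups interchange by rotation about C2–C3, so no regiochemistry arises. In the second event C11 must choose C12 over C7 of the ring C enone and over the carbonyl groups; C12 is doubly activated and reached through a six-membered transition state, whereas aldol additions to C3 or C5 are reversible and cannot dehydrate at a bridgehead.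

Step 9
Reactants: 15 (4R,8R,11R,12R)-tetracyclic enol diketone
Product: 16 (4R,8R,11R,12R)-C1 enol trifluoromethanesulfonate of 15 (C1–OSO2CF3, C1=C2 conjugated to the C3 ketone)
Conditions: Tf2O, Et3N, CH2Cl2, −78 °C
Reagents that add atoms: trifluoromethanesulfonic anhydride, O=S(=O)(OS(=O)(=O)C(F)(F)F)C(F)(F)F
Why: O-Sulfonylation of a 1,3-diketone; the C1 oxygen is flanked only by the C14 methylene, whereas the C3 oxygen is shielded by quaternary C4, whose equatorial methyl group lies close to the carbonyl plane, so the triflate should form at C1. The C10 ketone is not enolised by the amine at −78 °C.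

Step 10
Reactants: 16 (4R,8R,11R,12R)-C1 enol trifluoromethanesulfonate; 17 tributyl(methoxymethyl)stannane
Product: 18 (4R,8R,11R,12R)-10-oxo compound (alterbrassicicene C with a ketone in place of the C10 carbinol)
Conditions: Pd(PPh3)4 (5 mol %), LiCl (3 equiv), 1,4-dioxane, 90 °C
Reagents that add atoms: none
Why: Stille coupling of a β-triflyloxy enone, which adds readily to zerovalent palladium, with an α-alkoxymethylstannane that transfers its oxygen-bearing CH2 group in preference to butyl. The neutral conditions spare the base-sensitive non-enolisable 1,3-diketone.

Step 11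
Reactants: 18 (4R,8R,11R,12R)-10-oxo compound
Product: 19 alterbrassicicene C, (4R,8R,10S,11S,12R)
Conditions: NaBH4 (1 equiv), MeOH–CH2Cl2 (1:1), −78 °C; AcOH quench at −78 °C
Reagents that add atoms: none
Why: At −78 °C borohydride reduces the saturated C10 ketone faster than the conjugated, neopentyl-type carbonyl groups C3 and C5. Hydride enters from the open exo face of the oxan-4-one (the endo face is covered by the C3 bridge) and should give the axial, endo (10S) alcohol; the cold acidic quench keeps the alkoxide from attacking C3.

## Compound list

1 | tert-butyl 2-methyl-3-oxobutanoate | CC(=O)C(C)C(=O)OC(C)(C)C | starting material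
2 | 1-bromo-3-methylbutan-2-one | CC(C)C(=O)CBr | starting material
3 | tert-butyl (2R)-2-acetyl-2,5-dimethyl-4-oxohexanoate | CC(C)C(=O)C[C@](C)(C(C)=O)C(=O)OC(C)(C)C | intermediate
4 | tert-butyl (1R)-1-methyl-2-oxo-4-(propan-2-yl)cyclopent-3-ene-1-carboxylate | C1C(C(C)C)=CC(=O)[C@]1(C)C(=O)OC(C)(C)C | intermediate
5 | tert-butyl (1R)-2-[(tert-butyldimethylsilyl)oxy]-1-methyl-4-(propan-2-yl)cyclopenta-2,4-diene-1-carboxylate | C1=C(C(C)C)C=C(O[Si](C)(C)C(C)(C)C)[C@]1(C)C(=O)OC(C)(C)C | intermediate
6 | 1-hydroxybutan-2-one | CCC(=O)CO | starting material
7 | 2-oxobutanal | CCC(=O)C=O | intermediate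
8 | tert-butyl (1R)-5-(1-hydroxy-2-oxobutyl)-1-methyl-2-oxo-4-(propan-2-yl)cyclopent-3-ene-1-carboxylate (mixture at the two new centres) | CCC(=O)C(O)C1C(C(C)C)=CC(=O)[C@]1(C)C(=O)OC(C)(C)C | intermediate
9 | tert-butyl (1R)-1-methyl-2-oxo-5-(2-oxobutylidene)-4-(propan-2-yl)cyclopent-3-ene-1-carboxylate | CCC(=O)C=C1C(C(C)C)=CC(=O)[C@]1(C)C(=O)OC(C)(C)C | intermediate
10 | (1R)-1-methyl-2-oxo-5-(2-oxobutylidene)-4-(propan-2-yl)cyclopent-3-ene-1-carboxylic acid | CCC(=O)C=C1C(C(C)C)=CC(=O)[C@]1(C)C(=O)O | intermediate
11 | cyclopentane-1,3-dione | O=C1CCC(=O)C1 | starting material
12 | 3-oxocyclopent-1-en-1-yl (1R)-1-methyl-2-oxo-5-(2-oxobutylidene)-4-(propan-2-yl)cyclopent-3-ene-1-carboxylate | CCC(=O)C=C1C(C(C)C)=CC(=O)[C@]1(C)C(=O)OC2=CC(=O)CC2 | intermediate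
13 | 3-hydroxy-2-{[(1R)-1-methyl-2-oxo-5-(2-oxobutylidene)-4-(propan-2-yl)cyclopent-3-en-1-yl]carbonyl}cyclopent-2-en-1-one | CCC(=O)C=C1C(C(C)C)=CC(=O)[C@]1(C)C(=O)C2=C(O)CCC2=O | intermediate
14 | (4R,8R)-dihydropyranone: ether oxygen joins C8 and C12, C12=C2 enol ether, ketones at C1, C3, C5 and C10, 2-oxobutyl group on C8 | O=C1CCC2=C1C(=O)[C@@]3(C)C(=O)C=C(C(C)C)[C@@]3(CC(=O)CC)O2 | intermediate
15 | (4R,8R,11R,12R)-tetracyclic enol diketone: C1–OH, C1=C2, ketones at C3, C5 and C10 | OC1=C2C(=O)[C@@]3(C)C(=O)C=C(C(C)C)[C@]34CC(=O)[C@H](C)[C@@]2(CC1)O4 | intermediate
16 | (4R,8R,11R,12R)-C1 enol trifluoromethanesulfonate of 15 | O=S(=O)(OC1=C2C(=O)[C@@]3(C)C(=O)C=C(C(C)C)[C@]34CC(=O)[C@H](C)[C@@]2(CC1)O4)C(F)(F)F | intermediate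
17 | tributyl(methoxymethyl)stannane | CCCC[Sn](CCCC)(CCCC)COC | starting material
18 | (4R,8R,11R,12R)-10-oxo compound (10-dehydroalterbrassicicene C) | COCC1=C2C(=O)[C@@]3(C)C(=O)C=C(C(C)C)[C@]34CC(=O)[C@H](C)[C@@]2(CC1)O4 | intermediate
19 | alterbrassicicene C, (4R,8R,10S,11S,12R) | COCC1=C2C(=O)[C@@]3(C)C(=O)C=C(C(C)C)[C@]34C[C@H](O)[C@H](C)[C@@]2(CC1)O4 | target

## Step count and least certain steps

Total step count: 11. Longest linear sequence: 10 steps (steps 1, 2, 3, 5, 6, 7, 8, 9, 10, 11); step 4 is a one-step branch.

**Step 8 (key step).** The acidic tricarbonyl enolate is a weak oxygen nucleophile, so the first addition may be slow. Meanwhile the base-generated C11 enolate may attack C7 of the ring C enone. Once the ether exists, β-elimination of the C12–O bond followed by retro-aldol cleavage at C8 may drain material. The fallback makes the two bonds one at a time without free enolates. From 13, catalytic camphorsulfonic acid in toluene should effect the oxa-Michael addition alone and allow isolation of 14. Soft enolisation of its ethyl ketone with Me3SiOTf/Et3N should give the (Z)-trimethylsilyl enol ether F1. A catalytic amount of Me3SiOTf (or TiCl4) in CH2Cl2 at −78 °C should then trigger an intramolecular Mukaiyama–Michael addition of C11 to C12. Aqueous work-up returns to the route at 15.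

**Step 1.** Enantiofacial discrimination may be poor because the acyclic enolate of 1 can adopt two geometries, and 2 may be consumed by the base. The fallback is auxiliary control. 1 is condensed with tert-butyl valinate (using the enantiomer that the required sense demands) to the chelated enamino ester F2. Deprotonation with LDA, alkylation with 2 at −78 °C and mild acidic hydrolysis of the imine return to the route at 3 and release the auxiliary.

**Step 5.** The dienol ether may be attacked at C6 instead of C8, 7 may oligomerise under the Lewis acid, or the aldol adduct may eliminate incompletely. The fallback fixes the site of bond formation by phosphorus. 5 is brominated at C8 with N-bromosuccinimide to the γ-bromo enone F3. A Michaelis–Arbuzov reaction with P(OMe)3 gives the phosphonate F4. A Horner–Wadsworth–Emmons reaction with 7 (LiCl, iPr2NEt, MeCN) forms C8=C9 directly and returns to the route at 9.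

**Step 7.** The β-keto acid 10 may decarboxylate before it is activated, and the hindered acyl group may stall at the O-acyl stage (12) without migrating to carbon. The fallback makes the C2–C3 bond by direct C-acylation of a carbon nucleophile. 10 is converted with oxalyl chloride and catalytic DMF into the acid chloride F5. 11 is converted with Me3SiOTf/Et3N into 1,3-bis(trimethylsilyloxy)cyclopenta-1,3-diene F6. F6 is acylated by F5 at its central carbon C2 in CH2Cl2, and hydrolytic work-up returns to the route at 13.

**Step 11.** One of the enone carbonyl groups may be reduced as well, or the newly formed endo alkoxide may add across the ring to C3 and open the non-enolisable diketone by retro-Claisen cleavage. The fallback is an enzymatic reduction of 18 at pH 7 with a ketoreductase chosen by screening for the (10S) alcohol, with NADPH recycled by glucose and glucose dehydrogenase. No alkoxide is formed and conjugated ketones are poor substrates. The product is 19, and no new compound is made (entry F0).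

## Further compounds

F1 | step 8 | (Z)-trimethylsilyl enol ether of 14 (C10–OSiMe3, C10=C11) | O=C1CCC2=C1C(=O)[C@@]3(C)C(=O)C=C(C(C)C)[C@@]3(C/C(O[Si](C)(C)C)=C/C)O2
F2 | step 1 | tert-butyl (2Z)-3-[(1-tert-butoxy-3-methyl-1-oxobutan-2-yl)amino]-2-methylbut-2-enoate (one enantiomer; the structure does not show the hand of the auxiliary) | CC(C)C(N/C(C)=C(/C)C(=O)OC(C)(C)C)C(=O)OC(C)(C)C
F3 | step 5 | tert-butyl (1R)-5-bromo-1-methyl-2-oxo-4-(propan-2-yl)cyclopent-3-ene-1-carboxylate | BrC1C(C(C)C)=CC(=O)[C@]1(C)C(=O)OC(C)(C)C
F4 | step 5 | tert-butyl (1R)-5-(dimethoxyphosphoryl)-1-methyl-2-oxo-4-(propan-2-yl)cyclopent-3-ene-1-carboxylate | COP(=O)(OC)C1C(C(C)C)=CC(=O)[C@]1(C)C(=O)OC(C)(C)C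
F5 | step 7 | (1R)-1-methyl-2-oxo-5-(2-oxobutylidene)-4-(propan-2-yl)cyclopent-3-ene-1-carbonyl chloride | CCC(=O)C=C1C(C(C)C)=CC(=O)[C@]1(C)C(Cl)=O
F6 | step 7 | 1,3-bis(trimethylsilyloxy)cyclopenta-1,3-diene | C[Si](C)(C)OC1=CC(O[Si](C)(C)C)=CC1
F0 | step 11 | none | none
A1 | alternative 1 | 5-8-5 hydroxy dienetrione with free C8–OH, C11=C12 and C1=C2 alkenes and ketones at C3, C5 and C10, C4 and C8 configured as in 19 | COCC1=C2C(=O)[C@@]3(C)C(=O)C=C(C(C)C)[C@]3(O)CC(=O)C(C)=C2CC1
A2 | alternative 2 | vinylogous ester in which the enol oxygen of a ring A cyclopentane-1,3-dione is bound to C8 of a ring C-fused 2-methylcyclohexane-1,3-dione | O=C1C=C(CC1)O[C@@]23CC(=O)C(C)C(=O)[C@@]2(C)C(=O)C=C3C(C)C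
A3 | alternative 3 | dispiro oxan-4-ol carrying the ring A vinyl iodide (iodine on C2) and the ring C enone with hydrogen on C4 | COCC1=C(I)[C@]2(CC1)O[C@]3(C[C@H](O)[C@@H]2C)C(C(C)C)=CC(=O)[C@H]3C
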